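The rate constants come from no measurement; what happens was integrated by code.

The question is how much substrate this flask has consumed at the asked time and what pH it then shows.

    weak acid + target → side product (k1 = 3.9 L mol⁻¹ h⁻¹)
    target → over-reaction product (k2 = 1.8 × 10⁻⁴ h⁻¹)
    substrate + acid → weak acid + acid + target (k3 = 220 L mol⁻¹ h⁻¹)
    weak acid ⇌ conjugate base + acid, settled at all times (K4 = 2.5 × 10⁻⁵ M)
    substrate → weak acid + target (k5 = 0.042 h⁻¹)

substrate 0.20 M; acid 0.600 mM; time 20 h

* part of the substrate that has reacted at 20 h
* pH of the solution at 20 h

- acid is the free proton; pH is minus the decimal logarithm of its molar concentration
- run time (flask): 20 h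

**Acid balance.** Acid is the smaller charge, 0.600 mM against 0.20 M of substrate, and the catalysed path returns it, so c(acid) equals its charge plus c(conjugate base), while the fast balance requires c(acid) × c(conjugate base) = 2.5 × 10⁻⁵ M × c(weak acid). The doubling level is 0.0288 M: the weak acid at which free acid stands at twice its charge.

**Two extremes.** If weak acid released no acid, substrate would decay with the pseudo-first-order constant 0.174 h⁻¹. If the whole substrate charge stood as weak acid from the start, c(acid) would be 2.56 mM and the constant 0.604 h⁻¹, leaving <0.001 % of the substrate. The real flask lies between, so more than 96.9 % has reacted.

**Final acid.** Weak acid and target form together and leave together by the first step, the second being slow (half-life 160 d against 20 h), so target stays nearly equal to weak acid and conjugate base counted together. Released all at once, they would fall to 0.0120 M; later release leaves somewhat more. That is below the doubling level, and the balance gives c(acid) = 0.925 mM, so pH 3.03.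

**The forecast.** It gave 99.8 % and pH 3, holding that “its partial dissociation on top of the original 0.6 mM acid leaves about 1 mM free proton”.

**The result.** This flask gives 99.9 % reacted and pH 2.99. Its weak acid reads 0.0167 M at 20.0 h, below the doubling level, and the balance then gives 169 % of the acid charge, where the flask reads 169 %. The neighbour flask, the same charge read at 5.0 h, holds 0.0727 M of weak acid, above the doubling level; the balance gives 280 % of the charge, and that flask reads 280 %.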